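**Remarks on the chemistry.** Ring A is the benzene ring: C1 carries the acyl group, C2, C4 and C6 carry oxygen, C3 and C5 carry the CH2 bridges. Rings B and C are the two pyranones. (R)-2-Methylbutanoic acid 17 is assumed to be bought in high enantiomeric purity. Pyranone 26 is made in two steps and not assumed to be a catalogue compound.

## Analysis of the target

The target consists of three monocycles. Ring A is a fully substituted acylphloroglucinol. C3 and C5 of ring A are each joined through a CH2 bridge to C3 of a 6-ethyl-4-hydroxy-5-methyl-2H-pyran-2-one (rings B and C). There is one stereocenter, the (R)-configured α-carbon of the 2-methylbutanoyl group on C1. It has no partner to relate to, but it sits next to an aryl ketone and can be lost by enolization. Apart from this center the two halves of the molecule are constitutionally identical, so both bridges can be formed in the same way and in the same operation. The sensitive groups are: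
- the two methylene bridges, which can fragment to a quinone methide and a pyranone under acid or base;
- the electron-rich polyphenol;
- the acidic 4-hydroxypyranones, which also act as oxygen nucleophiles;
- the α-stereocenter.

The difficulty is regiochemical and chemoselective: six different ring positions must be filled without error, and the bridges must be made without homo-coupling. The strategy rests on the strict alternation around ring A, oxygen at C2, C4 and C6 and carbon at C1, C3 and C5. A cyclobutenone supplies C6, C1, C2 and C3 with oxygen on C6 and C2. A siloxyalkyne supplies C4 and C5 with oxygen on C4.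

## Retrosynthetic reasoning

**31 to 30.** The last bond cut is the O–ethyl bond at C2. This oxygen arrives as an ethyl ether, the most robust of the three oxygen masks, so it is removed last. The C6 hydroxyl already occupies the ketone in a chelate, so a cleavage that depends on chelation to the carbonyl would stall. The forward step therefore needs a boron trihalide that cleaves an aryl alkyl ether unassisted.

**30 to 21 and two molecules of 26.** Both bonds between a bridge CH2 and C3 of a pyranone are cut. The cut is made on the pyranone side because each CH2 is already on ring A, carrying a methoxy leaving group next to a free hydroxyl. Ring A can thus only be the electrophile (ortho-quinone methides 27 and 29) and 26 only the nucleophile. Cutting on the ring A side would need free ring carbons and a separate one-carbon electrophile, and would allow pyranone–pyranone and ring A–ring A coupling. Because both arms receive the same pyranone, the two alkylations are run in one flask through mono-adduct 28.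

**21 to 20.** The Si–O bond at C4 is cut. Removing the silyl group gives the C3 arm an ortho hydroxyl of its own, so both arms can ionize by the same ortho pathway.

**20 to 18, then to 16 and 17, then to 15.** The C1–acyl bond is traced back to an ester on the C6 oxygen. A Lewis-acid acylation of 15 is avoided because the CH2OMe groups on a trioxygenated ring would ionize. Instead the acyl group is delivered within the molecule under basic conditions: bromine at C1, the ester on O6, bromine–lithium exchange to aryllithium 19, and a 1,3 shift of the acyl group from oxygen to carbon. C1 is the only unsubstituted ring carbon of 15, so the bromination has one possible site. The stereocenter comes from acid 17 and is not made in the route.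

**15 to 6 and 10.** Ring A itself is disconnected at C5–C6, C3–C4 and C1–C6. This returns a 3-alkoxycyclobutenone carrying one CH2OMe arm and a siloxyalkyne carrying the other. The gain is that all six substituents, with the three oxygens already differentiated as hydroxyl, silyl ether and ethyl ether, are set in one step from two small pieces. The forward reaction must open 6, add the resulting ketene to 10 with one regiochemistry, and close the six-membered ring.

**6 to 3 and 4, then 3 to 1.** The cyclobutenone is cut into ketene 5 (from 4) and ynol ether 3. The polarization of the ynol ether fixes which carbon bears the ethoxy group. 3 comes from 1 by attaching a methoxymethyl group to the acetylide carbon.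

**10 to 7.** The siloxyalkyne is cut at the C–O bond: the terminal alkyne 7 is oxidized at carbon through acetylide 8 and ynolate 9, and the oxygen is silylated.

**26 to 25, then to 22 and 23.** The pyranone is opened at the lactone C–O bond to dioxo ester 25. 25 is cut at C4–C5 into the dianion of 22 and Weinreb amide 23.

## Alternatives that were turned down

**Alternative 1: both pyranones annulated onto a bis-malonyl core.**
- Disconnection: rings B and C are each cut at C4–C5 and O1–C2, leaving ring A with two malonyl units on its CH2 arms.
- Forward key step: the tetra-acid chloride A2 reacts with two equivalents of the silyl enol ether A3. Each arm undergoes C-acylation and then enol O-acylation, giving the bis-pyranone A1.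
- For: ring A is taken from an existing phloroglucinol ether, both heterocycles form in one operation, and the enol partner is symmetric. The chemistry is classical acylation, so on precedent this route is stronger than the chosen key step.
- Against: A2 carries two monosubstituted malonyl dichlorides, which lose HCl to chlorocarbonyl ketenes and oligomerize, and four acylations must all succeed. A1 still lacks the acyl group. The free ring carbon would have to be acylated in the presence of two acid-labile bridges and two enolic pyranone hydroxyls that compete as O-nucleophiles, and the stereocenter would meet a Lewis acid at the last stage.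
- Comparison: the chosen route is riskier in its key step. In return it places the acyl group by intramolecular delivery to the only free carbon before any pyranone is present, and it makes the pyranone once as a simple compound and uses it twice.

**Alternative 2: ring A by Claisen recyclization of a pyranone.**
- Disconnection: ring A is cut at C1–C2 and traced to a linear tetraketide masked as pyranone A5.
- Forward key step: a magnesium alkoxide in the parent alcohol opens A5 to trioxo ester A6. The methylene between the two ketones of A6 attacks the ester carbonyl and closes ring A, giving acylphloroglucinol A4.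
- For: it is biomimetic, short and free of protecting groups, and it delivers ring A with the (R)-acyl group in place. In step count it is the strongest of the four strategies, and the fallback for the key step below reaches the same acylphloroglucinol.
- Against: A6 can close by aldol condensation to a resorcylate instead of by Claisen condensation. The stereocenter sits α to a ketone in a polycarbonyl chain under alkoxide for the whole reaction, and A5 itself needs an epimerizable acyl donor. A4 has two free ring carbons and no CH2 arms, so the bridges must come from a separate one-carbon electrophile in a three-component coupling where homo-coupling and mono- versus bis-alkylation must be controlled.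
- Comparison: the chosen route is longer. In return the arms are already on ring A with leaving groups, so the polarity of bridge formation is fixed and homo-coupling is excluded by structure.

**Alternative 3: both triketide chains by γ-acylation of a tetra-anion.**
- Disconnection: the bond between the methyl-bearing carbon and the propionyl carbonyl is cut in each future pyranone chain.
- Forward key step: the bis(β-keto ester) A8 is deprotonated four times, by a hydride base and then an alkyllithium. Both γ-carbanions are acylated by Weinreb amide 23 to give A7. No ring closes.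
- For: it uses the same dianion acylation that makes 26 in the chosen route, which is well-established chemistry, and the later lactonization is simple.
- Against: a tetra-anion of a hindered, doubly α-benzylated substrate is likely to aggregate and to metalate incompletely. The product is more acidic than the anion and quenches it. A7 is a mixture of diastereomers and tautomers. The step makes two bonds and no ring, and two lactonizations, debenzylation and the late acylation of ring A still follow. A8 also needs a bis(benzylic halide) of a phloroglucinol ether, which is a quinone methide precursor and hard to handle.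
- Comparison: on precedent of the individual reaction it is equal to steps 9 and 10 of the chosen route. The chosen route applies that reaction once to a simple substrate and leaves the complexity to a single ring-forming step.

Key step: step 4

## Route

Step 1
Reactants: 1 ethoxyethyne (ethoxyacetylene)
Product: 3 1-ethoxy-3-methoxyprop-1-yne, via lithium ethoxyacetylide 2 (not isolated)
Conditions: n-BuLi, THF, −78 °C; MeOCH2Cl, −78 → 0 °C
Reagents that add atoms: chloromethyl methyl ether, COCCl
Why: Deprotonation of the terminal ynol ether gives acetylide 2, which should displace chloride from the reactive α-chloro ether (acetylide alkylation); the basic medium protects the acid-sensitive ynol ether.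

Step 2
Reactants: 3 1-ethoxy-3-methoxyprop-1-yne; 4 acetyl chloride
Product: 6 3-ethoxy-2-(methoxymethyl)cyclobut-2-en-1-one, via ketene 5 (not isolated)
Conditions: Et3N, MeCN, 0 °C → rt, slow addition of 4
Reagents that add atoms: none
Why: Dehydrochlorination of 4 gives ketene 5, which should undergo thermal (2+2) cycloaddition with the electron-rich ynol ether; the alkyne carbon remote from the ethoxy group bonds to the ketene carbonyl carbon, so CH2OMe ends up on C2 and OEt on C3 of the cyclobutenone (ketene–alkoxyalkyne cycloaddition).

Step 3
Reactants: 7 3-methoxyprop-1-yne (methyl propargyl ether)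
Product: 10 triisopropyl[(3-methoxyprop-1-yn-1-yl)oxy]silane, via lithium acetylide 8 (not isolated), via lithium ynolate 9 (not isolated)
Conditions: n-BuLi, THF, −78 °C; LiOOt-Bu (from t-BuOOH, LiN(SiMe3)2), −78 → 0 °C; i-Pr3SiOTf, −78 → 0 °C
Reagents that add atoms: lithium tert-butyl peroxide, CC(C)(C)O[O-].[Li+]; triisopropylsilyl trifluoromethanesulfonate, CC(C)[Si](OS(=O)(=O)C(F)(F)F)(C(C)C)C(C)C
Why: Acetylide 8 should be oxidized at carbon by the electrophilic oxygen of the lithium peroxide to ynolate 9 (oxidation of a lithium acetylide to an ynolate), and the hindered silyl triflate should trap 9 on oxygen; the bulky silyl group makes the ynol ether isolable.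

Step 4
Reactants: 6 3-ethoxy-2-(methoxymethyl)cyclobut-2-en-1-one; 10 triisopropyl[(3-methoxyprop-1-yn-1-yl)oxy]silane
Product: 15 5-ethoxy-2,4-bis(methoxymethyl)-3-[(triisopropylsilyl)oxy]phenol, via vinylketene 11 (not isolated), via vinylcyclobutenone 12 (not isolated), via dienylketene 13 (not isolated), via cyclohexadienone 14 (not isolated)
Conditions: 10 (1.2 equiv), toluene, 80 → 110 °C, sealed tube, Ar
Reagents that add atoms: none
Why: Proposed new method: on heating, 6 should open by four-electron conrotatory electrocyclic cleavage of its C1–C4 bond to vinylketene 11, whose ketene C=C should add to 10 in a (2+2) cycloaddition in which the alkyne carbon remote from oxygen bonds to the ketene carbonyl carbon (ring A bond C5–C6) and the oxygen-bearing alkyne carbon to the ketene α-carbon (bond C3–C4), giving vinylcyclobutenone 12. A second four-electron opening of 12 gives dienylketene 13, which closes ring A by thermal disrotatory six-electron electrocyclization between the ketene carbon and the terminal CH2 (bond C1–C6) to dienone 14, and enolization of 14 gives phenol 15. The closest known reaction type is the Danheiser benzannulation of 3-alkyl- and 3-aryl-cyclobutenones with siloxyalkynes to resorcinol monosilyl ethers; what has not been shown is a 3-alkoxycyclobutenone as the four-carbon partner, whose vinylogous-ester stabilization should raise the temperature of the first opening and whose ethoxy group becomes the third ring oxygen. No stereocenter is formed, since the quaternary carbon of racemic 12 becomes aromatic. The step needs one regiochemistry in the ketene–alkyne cycloaddition, and the polarization of the siloxyalkyne secures it, so the three oxygens end up mutually meta with each CH2OMe arm between two of them. It also needs the geometry of 13 with the ketene and the ethoxyvinyl group cis; the opening of 12 is reversible, so the unproductive isomer can return and drain through the irreversible aromatization. Chemoselectivity against acylation of the product phenol by 11 rests on the slight excess of 10 and on the lowest workable temperature.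

Step 5
Reactants: 15 5-ethoxy-2,4-bis(methoxymethyl)-3-[(triisopropylsilyl)oxy]phenol
Product: 16 2-bromo-3-ethoxy-4,6-bis(methoxymethyl)-5-[(triisopropylsilyl)oxy]phenol
Conditions: NBS, CH2Cl2, −78 → 0 °C, dark
Reagents that add atoms: N-bromosuccinimide, O=C1CCC(=O)N1Br
Why: Electrophilic aromatic bromination; the only unsubstituted ring carbon (C1) is ortho to the hydroxyl and the ethoxy group and para to the siloxy group, so it should react at low temperature, and no strong acid is set free that could ionize the benzylic ethers.

Step 6
Reactants: 16 2-bromo-3-ethoxy-4,6-bis(methoxymethyl)-5-[(triisopropylsilyl)oxy]phenol; 17 (R)-2-methylbutanoic acid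
Product: 18 2-bromo-3-ethoxy-4,6-bis(methoxymethyl)-5-[(triisopropylsilyl)oxy]phenyl (2R)-2-methylbutanoate
Conditions: N,N'-dicyclohexylcarbodiimide (DCC), 4-(dimethylamino)pyridine (DMAP, cat.), CH2Cl2, 0 °C → rt
Reagents that add atoms: none
Why: Steglich esterification of the hindered phenol with the carbodiimide-activated acid and DMAP as acyl-transfer catalyst; no strong base is present, so the α-stereocenter of 17, the only stereocenter of the target, should be carried over unchanged.

Step 7
Reactants: 18 2-bromo-3-ethoxy-4,6-bis(methoxymethyl)-5-[(triisopropylsilyl)oxy]phenyl (2R)-2-methylbutanoate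
Product: 20 (2R)-1-{2-ethoxy-6-hydroxy-3,5-bis(methoxymethyl)-4-[(triisopropylsilyl)oxy]phenyl}-2-methylbutan-1-one, via aryllithium 19 (not isolated)
Conditions: n-BuLi (1.05 equiv), THF, −78 °C; AcOH, −78 °C
Reagents that add atoms: none
Why: Bromine–lithium exchange at the aryl bromide flanked by two oxygens should outrun addition of n-BuLi to the hindered ester; aryllithium 19 attacks the neighbouring ester carbonyl and the acyl group shifts from O6 to C1 (anionic ortho-Fries rearrangement triggered by halogen–metal exchange). No Lewis acid touches the benzylic ethers, and protonation at −78 °C before warming should keep the α-stereocenter intact.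

Step 8
Reactants: 20 (2R)-1-{2-ethoxy-6-hydroxy-3,5-bis(methoxymethyl)-4-[(triisopropylsilyl)oxy]phenyl}-2-methylbutan-1-one
Product: 21 (2R)-1-[2-ethoxy-4,6-dihydroxy-3,5-bis(methoxymethyl)phenyl]-2-methylbutan-1-one
Conditions: Bu4NF, AcOH, THF, 0 °C
Reagents that add atoms: none
Why: Fluoride cleaves the aryl silyl ether (Si–F bond formation, with the phenoxide para to the ketone as leaving group); buffering with AcOH protonates the phenoxide at once so that it does not expel methoxide from the flanking CH2OMe groups.

Step 9
Reactants: 22 methyl 3-oxopentanoate; 23 N-methoxy-N-methylpropanamide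
Product: 25 methyl 4-methyl-3,5-dioxoheptanoate (racemic, keto–enol mixture), via dianion 24 (not isolated)
Conditions: NaH, THF, 0 °C; n-BuLi, 0 °C; 23 (0.5 equiv), 0 °C → rt; aq. HCl
Reagents that add atoms: none
Why: Sequential deprotonation gives the 2,4-dianion 24, which reacts at its more nucleophilic γ-carbon with the Weinreb amide; the chelated tetrahedral adduct prevents over-addition (γ-acylation of a β-keto ester dianion), and 22 is used in excess because the product is more acidic than 22.

Step 10
Reactants: 25 methyl 4-methyl-3,5-dioxoheptanoate
Product: 26 6-ethyl-4-hydroxy-5-methyl-2H-pyran-2-one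
Conditions: 1,8-diazabicyclo[5.4.0]undec-7-ene (DBU), toluene, 110 °C
Reagents that add atoms: none
Why: Base-mediated lactonization: the enol oxygen of the C5 ketone attacks the methyl ester with loss of methoxide, and the product settles as the 4-hydroxy-2-pyranone tautomer (standard closure of a 3,5-dioxo ester).

Step 11
Reactants: 21 (2R)-1-[2-ethoxy-4,6-dihydroxy-3,5-bis(methoxymethyl)phenyl]-2-methylbutan-1-one; 26 6-ethyl-4-hydroxy-5-methyl-2H-pyran-2-one
Product: 30 3,3'-{[4-ethoxy-2,6-dihydroxy-5-[(2R)-2-methylbutanoyl]-1,3-phenylene]bis(methylene)}bis(6-ethyl-4-hydroxy-5-methyl-2H-pyran-2-one), via quinone methide 27 (not isolated), via mono-adduct 28 (not isolated), via quinone methide 29 (not isolated)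
Conditions: 26 (3 equiv), toluene, 110 °C, 4 Å molecular sieves
Reagents that add atoms: none
Why: Each ortho-hydroxybenzyl methyl ether should lose methanol on heating, assisted by the acidic pyranone, to an ortho-quinone methide (27, then 29 from mono-adduct 28), and the enol carbon C3 of 26 adds to it in Michael fashion with rearomatization of ring A (thermal ortho-quinone methide alkylation of a 1,3-dicarbonyl). Ring A has no free carbon and 26 has no electrophilic site, so only cross-coupling is possible; the order in which the arms react is immaterial because both receive the same pyranone.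

Step 12
Reactants: 30 3,3'-{[4-ethoxy-2,6-dihydroxy-5-[(2R)-2-methylbutanoyl]-1,3-phenylene]bis(methylene)}bis(6-ethyl-4-hydroxy-5-methyl-2H-pyran-2-one)
Product: 31 3,3'-{[2,4,6-trihydroxy-5-[(2R)-2-methylbutanoyl]-1,3-phenylene]bis(methylene)}bis(6-ethyl-4-hydroxy-5-methyl-2H-pyran-2-one) (CNP0174567.1)
Conditions: BBr3 (excess), CH2Cl2, −78 → 0 °C; H2O
Reagents that add atoms: none
Why: BBr3 complexes the aryl ether oxygen and bromide attacks the ethyl carbon, freeing the C2 hydroxyl on hydrolysis (Lewis-acid ether cleavage); it does not need the ketone as an anchor, which the C6 hydroxyl already occupies, and the low temperature is meant to spare the methylene bridges and the α-stereocenter.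

## Compound list

1 | ethoxyethyne (ethoxyacetylene) | CCOC#C | starting material
2 | (ethoxyethynyl)lithium | CCOC#C[Li] | intermediate
3 | 1-ethoxy-3-methoxyprop-1-yne | CCOC#CCOC | intermediate
4 | acetyl chloride | CC(Cl)=O | starting material
5 | ketene (ethenone) | C=C=O | intermediate
6 | 3-ethoxy-2-(methoxymethyl)cyclobut-2-en-1-one | CCOC1=C(COC)C(=O)C1 | intermediate
7 | 3-methoxyprop-1-yne (methyl propargyl ether) | COCC#C | starting material
8 | (3-methoxyprop-1-yn-1-yl)lithium | COCC#C[Li] | intermediate
9 | lithium 3-methoxyprop-1-yn-1-olate | COCC#C[O-].[Li+] | intermediate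
10 | triisopropyl[(3-methoxyprop-1-yn-1-yl)oxy]silane | COCC#CO[Si](C(C)C)(C(C)C)C(C)C | intermediate
11 | 3-ethoxy-2-(methoxymethyl)buta-1,3-dien-1-one | C=C(OCC)C(COC)=C=O | intermediate
12 | 4-(1-ethoxyethenyl)-2,4-bis(methoxymethyl)-3-[(triisopropylsilyl)oxy]cyclobut-2-en-1-one (racemic) | O=C1C(COC)=C(O[Si](C(C)C)(C(C)C)C(C)C)C1(COC)C(OCC)=C | intermediate
13 | (3E)-5-ethoxy-2,4-bis(methoxymethyl)-3-[(triisopropylsilyl)oxy]hexa-1,3,5-trien-1-one | O=C=C(COC)\C(O[Si](C(C)C)(C(C)C)C(C)C)=C(\COC)C(OCC)=C | intermediate
14 | 5-ethoxy-2,4-bis(methoxymethyl)-3-[(triisopropylsilyl)oxy]cyclohexa-2,4-dien-1-one | O=C1CC(OCC)=C(COC)C(O[Si](C(C)C)(C(C)C)C(C)C)=C1COC | intermediate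
15 | 5-ethoxy-2,4-bis(methoxymethyl)-3-[(triisopropylsilyl)oxy]phenol | CCOc1cc(O)c(COC)c(O[Si](C(C)C)(C(C)C)C(C)C)c1COC | intermediate
16 | 2-bromo-3-ethoxy-4,6-bis(methoxymethyl)-5-[(triisopropylsilyl)oxy]phenol | CCOc1c(Br)c(O)c(COC)c(O[Si](C(C)C)(C(C)C)C(C)C)c1COC | intermediate
17 | (R)-2-methylbutanoic acid | CC[C@@H](C)C(=O)O | starting material
18 | 2-bromo-3-ethoxy-4,6-bis(methoxymethyl)-5-[(triisopropylsilyl)oxy]phenyl (2R)-2-methylbutanoate | CC[C@@H](C)C(=O)Oc1c(Br)c(OCC)c(COC)c(O[Si](C(C)C)(C(C)C)C(C)C)c1COC | intermediate
19 | {2-ethoxy-3,5-bis(methoxymethyl)-6-{[(2R)-2-methylbutanoyl]oxy}-4-[(triisopropylsilyl)oxy]phenyl}lithium | CC[C@@H](C)C(=O)Oc1c([Li])c(OCC)c(COC)c(O[Si](C(C)C)(C(C)C)C(C)C)c1COC | intermediate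
20 | (2R)-1-{2-ethoxy-6-hydroxy-3,5-bis(methoxymethyl)-4-[(triisopropylsilyl)oxy]phenyl}-2-methylbutan-1-one | CC[C@@H](C)C(=O)c1c(O)c(COC)c(O[Si](C(C)C)(C(C)C)C(C)C)c(COC)c1OCC | intermediate
21 | (2R)-1-[2-ethoxy-4,6-dihydroxy-3,5-bis(methoxymethyl)phenyl]-2-methylbutan-1-one | CC[C@@H](C)C(=O)c1c(O)c(COC)c(O)c(COC)c1OCC | intermediate
22 | methyl 3-oxopentanoate | CCC(=O)CC(=O)OC | starting material
23 | N-methoxy-N-methylpropanamide | CCC(=O)N(C)OC | starting material
24 | methyl 3-oxopentanoate 2,4-dianion (sodium lithium salt) | C[CH-]C(=O)[CH-]C(=O)OC.[Li+].[Na+] | intermediate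
25 | methyl 4-methyl-3,5-dioxoheptanoate (racemic) | CCC(=O)C(C)C(=O)CC(=O)OC | intermediate
26 | 6-ethyl-4-hydroxy-5-methyl-2H-pyran-2-one | CCc1oc(=O)cc(O)c1C | intermediate
27 | (2R)-1-[6-ethoxy-2-hydroxy-5-(methoxymethyl)-3-methylidene-4-oxocyclohexa-1,5-dien-1-yl]-2-methylbutan-1-one | CC[C@@H](C)C(=O)C1=C(O)C(=C)C(=O)C(COC)=C1OCC | intermediate
28 | 6-ethyl-3-({4-ethoxy-2,6-dihydroxy-3-(methoxymethyl)-5-[(2R)-2-methylbutanoyl]phenyl}methyl)-4-hydroxy-5-methyl-2H-pyran-2-one | CC[C@@H](C)C(=O)c1c(O)c(Cc2c(O)c(C)c(CC)oc2=O)c(O)c(COC)c1OCC | intermediate
29 | 3-({4-ethoxy-2-hydroxy-3-[(2R)-2-methylbutanoyl]-5-methylidene-6-oxocyclohexa-1,3-dien-1-yl}methyl)-6-ethyl-4-hydroxy-5-methyl-2H-pyran-2-one | CCc1oc(=O)c(CC2=C(O)C(C(=O)[C@H](C)CC)=C(OCC)C(=C)C2=O)c(O)c1C | intermediate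
30 | 3,3'-{[4-ethoxy-2,6-dihydroxy-5-[(2R)-2-methylbutanoyl]-1,3-phenylene]bis(methylene)}bis(6-ethyl-4-hydroxy-5-methyl-2H-pyran-2-one) | CCc1oc(=O)c(Cc2c(O)c(Cc3c(O)c(C)c(CC)oc3=O)c(OCC)c(C(=O)[C@H](C)CC)c2O)c(O)c1C | intermediate
31 | 3,3'-{[2,4,6-trihydroxy-5-[(2R)-2-methylbutanoyl]-1,3-phenylene]bis(methylene)}bis(6-ethyl-4-hydroxy-5-methyl-2H-pyran-2-one) | CCc1oc(=O)c(Cc2c(O)c(Cc3c(O)c(C)c(CC)oc3=O)c(O)c(C(=O)[C@H](C)CC)c2O)c(O)c1C | target

## Step count and least certain steps

Total step count: 12. Longest linear sequence: 9 steps (1, 2, 4, 5, 6, 7, 8, 11, 12).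

**Step 4 (key step, proposed new method).**
- Risk: the vinylogous-ester stabilization of 6 may push the first ring opening to a temperature at which the product phenol loses methanol from its ortho CH2OMe group, giving premature quinone methide formation followed by oligomerization or cycloaddition to the siloxyalkyne. The alkoxy-substituted vinylketene may also dimerize or acylate the product phenol faster than it is captured by 10.
- Fallback (known chemistry, gives up the construction of ring A): it sets out from 17 and 26 and comes back at 31. Acid 17 is converted with oxalyl chloride and catalytic DMF into (2R)-2-methylbutanoyl chloride F1. Friedel–Crafts acylation of phloroglucinol with F1 and AlCl3 gives (2R)-2-methyl-1-(2,4,6-trihydroxyphenyl)butan-1-one F2. Pyranone 26 is aminomethylated with dimethyl(methylidene)ammonium iodide to the Mannich base 3-[(dimethylamino)methyl]-6-ethyl-4-hydroxy-5-methyl-2H-pyran-2-one F3. Heating F2 with two equivalents of F3 should expel dimethylamine to give the pyranone methide 6-ethyl-5-methyl-3-methylidene-2H-pyran-2,4(3H)-dione F4. F4 adds to the two free ring carbons of F2, through the mono-adduct 6-ethyl-4-hydroxy-5-methyl-3-({2,4,6-trihydroxy-3-[(2R)-2-methylbutanoyl]phenyl}methyl)-2H-pyran-2-one F5, to 31.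

**Step 12.**
- Risk: acid-induced fragmentation of the methylene bridges (loss of a pyranonylmethyl unit from the protonated ring), acid-catalysed enolization that erodes the stereocenter, or incomplete ether cleavage because the many oxygen donors bind the reagent.
- Fallback: the ether is cleaved before the bridges exist. It sets out from 21 and comes back at 31. BBr3 on 21 should cleave the ethyl ether and turn both CH2OMe groups into CH2Br, giving (2R)-1-[3,5-bis(bromomethyl)-2,4,6-trihydroxyphenyl]-2-methylbutan-1-one F6. F6 is used crude with 26 and NaHCO3 in MeCN at 0 °C, and should pass through the monobromide 3-({3-(bromomethyl)-2,4,6-trihydroxy-5-[(2R)-2-methylbutanoyl]phenyl}methyl)-6-ethyl-4-hydroxy-5-methyl-2H-pyran-2-one F7 to 31.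

**Step 11.**
- Risk: slow ionization of the CH2OMe groups, because the acyl group lowers the donor strength of the ring. The second alkylation may then stall, or the quinone methides may be trapped by phenol oxygen to give oligomers.
- Fallback: the arms are activated one at a time by different triggers. It sets out from 20 and comes back at 28, and so at 30. Heating 20 with 26 alkylates the arm next to the free C6 hydroxyl and gives 6-ethyl-3-({4-ethoxy-2-hydroxy-5-(methoxymethyl)-3-[(2R)-2-methylbutanoyl]-6-[(triisopropylsilyl)oxy]phenyl}methyl)-4-hydroxy-5-methyl-2H-pyran-2-one F8. Bu4NF in the presence of 26 then frees the C4 phenoxide of 28, which expels methoxide at ambient temperature to 29 and is trapped to 30.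

**Step 7.**
- Risk: addition of n-BuLi to the ester carbonyl or enolization of the ester in competition with the exchange, leading to loss of the acyl group or erosion of the stereocenter; or protonation of the aryllithium before the acyl shift.
- Fallback: a radical instead of an organometallic acyl shift. It sets out from 15 and comes back at 20. Steglich esterification of 15 with 17 gives 5-ethoxy-2,4-bis(methoxymethyl)-3-[(triisopropylsilyl)oxy]phenyl (2R)-2-methylbutanoate F9. Irradiation at 254 nm (photo-Fries rearrangement) should move the acyl group to the only free ortho carbon, giving 20.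

**Step 2.**
- Risk: dimerization of ketene, or direct acylation of the ynol ether by 4, faster than the cycloaddition.
- Fallback: a more electrophilic ketene followed by reduction. It sets out from 3 and comes back at 6. Dichloroketene, from trichloroacetyl chloride and Zn(Cu) in Et2O, should add to 3 to give 4,4-dichloro-3-ethoxy-2-(methoxymethyl)cyclobut-2-en-1-one F10. Zn in AcOH then removes both chlorines to give 6.

## Further compounds

F1 | step 4 | (2R)-2-methylbutanoyl chloride | CC[C@@H](C)C(Cl)=O
F2 | step 4 | (2R)-2-methyl-1-(2,4,6-trihydroxyphenyl)butan-1-one | CC[C@@H](C)C(=O)c1c(O)cc(O)cc1O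
F3 | step 4 | 3-[(dimethylamino)methyl]-6-ethyl-4-hydroxy-5-methyl-2H-pyran-2-one | CCc1oc(=O)c(CN(C)C)c(O)c1C
F4 | step 4 | 6-ethyl-5-methyl-3-methylidene-2H-pyran-2,4(3H)-dione | CCC1=C(C)C(=O)C(=C)C(=O)O1
F5 | step 4 | 6-ethyl-4-hydroxy-5-methyl-3-({2,4,6-trihydroxy-3-[(2R)-2-methylbutanoyl]phenyl}methyl)-2H-pyran-2-one | CC[C@@H](C)C(=O)c1c(O)cc(O)c(Cc2c(O)c(C)c(CC)oc2=O)c1O
F6 | step 12 | (2R)-1-[3,5-bis(bromomethyl)-2,4,6-trihydroxyphenyl]-2-methylbutan-1-one | CC[C@@H](C)C(=O)c1c(O)c(CBr)c(O)c(CBr)c1O
F7 | step 12 | 3-({3-(bromomethyl)-2,4,6-trihydroxy-5-[(2R)-2-methylbutanoyl]phenyl}methyl)-6-ethyl-4-hydroxy-5-methyl-2H-pyran-2-one | CC[C@@H](C)C(=O)c1c(O)c(CBr)c(O)c(Cc2c(O)c(C)c(CC)oc2=O)c1O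
F8 | step 11 | 6-ethyl-3-({4-ethoxy-2-hydroxy-5-(methoxymethyl)-3-[(2R)-2-methylbutanoyl]-6-[(triisopropylsilyl)oxy]phenyl}methyl)-4-hydroxy-5-methyl-2H-pyran-2-one | CC[C@@H](C)C(=O)c1c(O)c(Cc2c(O)c(C)c(CC)oc2=O)c(O[Si](C(C)C)(C(C)C)C(C)C)c(COC)c1OCC
F9 | step 7 | 5-ethoxy-2,4-bis(methoxymethyl)-3-[(triisopropylsilyl)oxy]phenyl (2R)-2-methylbutanoate | CC[C@@H](C)C(=O)Oc1cc(OCC)c(COC)c(O[Si](C(C)C)(C(C)C)C(C)C)c1COC
F10 | step 2 | 4,4-dichloro-3-ethoxy-2-(methoxymethyl)cyclobut-2-en-1-one | CCOC1=C(COC)C(=O)C1(Cl)Cl
A1 | alternative 1 | 3,3'-{[2,4,6-tris(benzyloxy)-1,3-phenylene]bis(methylene)}bis(6-ethyl-4-hydroxy-5-methyl-2H-pyran-2-one) | CCc1oc(=O)c(Cc2c(OCc3ccccc3)cc(OCc3ccccc3)c(Cc3c(O)c(C)c(CC)oc3=O)c2OCc2ccccc2)c(O)c1C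
A2 | alternative 1 | 2,2'-{[2,4,6-tris(benzyloxy)-1,3-phenylene]bis(methylene)}dipropanedioyl tetrachloride | ClC(=O)C(Cc1c(OCc2ccccc2)cc(OCc2ccccc2)c(CC(C(Cl)=O)C(Cl)=O)c1OCc1ccccc1)C(Cl)=O
A3 | alternative 1 | (Z)-3-(trimethylsilyloxy)pent-2-ene | C/C=C(\O[Si](C)(C)C)CC
A4 | alternative 2 | (2R)-2-methyl-1-(2,4,6-trihydroxyphenyl)butan-1-one | O=C(c1c(O)cc(O)cc1O)[C@H](C)CC
A5 | alternative 2 | 4-hydroxy-6-[(3R)-3-methyl-2-oxopentyl]-2H-pyran-2-one | CC[C@@H](C)C(=O)Cc1cc(O)cc(=O)o1
A6 | alternative 2 | methyl (8R)-8-methyl-3,5,7-trioxodecanoate | CC[C@@H](C)C(=O)CC(=O)CC(=O)CC(=O)OC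
A7 | alternative 3 | dimethyl 2,2'-{[2,4,6-tris(benzyloxy)-1,3-phenylene]bis(methylene)}bis(4-methyl-3,5-dioxoheptanoate) (mixture of diastereomers and enol tautomers) | CCC(=O)C(C)C(=O)C(Cc1c(OCc2ccccc2)cc(OCc2ccccc2)c(CC(C(=O)OC)C(=O)C(C)C(=O)CC)c1OCc1ccccc1)C(=O)OC
A8 | alternative 3 | dimethyl 2,2'-{[2,4,6-tris(benzyloxy)-1,3-phenylene]bis(methylene)}bis(3-oxopentanoate) | CCC(=O)C(Cc1c(OCc2ccccc2)cc(OCc2ccccc2)c(CC(C(=O)OC)C(=O)CC)c1OCc1ccccc1)C(=O)OC
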